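**Plan**

1. Cuts, last to first: the three O–CH3 bonds; the C3–CO2H bond of unit B (the 5-aryloxy-6,7-dihydroxycoumarin half, coumarin numbering); the pyranone of unit B at C8a–O1, C4a–C4, C3=C4 and O1–C2, leaving an aryne of ring B, DMF and dimethyl malonate; then C8a–Si, the C4a oxygen (back to a formyl group) and the diaryl ether bond C5–O.
2. Enabling feature: in the benzene ring of unit B the adjacent carbons C8a and C4a carry O1 and C4, and only C4a has the C5 aryloxy oxygen beside it. This is the pattern that O/C addition across a 3-aryloxyaryne, polarised by that oxygen, delivers.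
3. Forward order: coumarin A is bought complete (isoscopoletin) and joined through its 6-OH to 2-bromo-3,4-dimethoxybenzaldehyde. The formyl carbon is exchanged for the C4a oxygen, C8a takes iodine and then silicon, and the lactone of unit B, the only ring that is built, closes in the three-component step. Ester removal and demethylation finish the route.
4. Silicon is placed on C8a and the triflate on C4a because this isomer comes from a phenol with a single free ortho carbon, so halogenation poses no regiochemical choice. It releases the same aryne as the reverse arrangement would.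
5. Stereochemistry: the target is achiral and has no stereogenic double bond, so nothing has to be set. The only selectivity issue is the regiochemistry of the aryne addition.

Key step: step 5

Remark: ArA = 7-methoxy-2-oxo-2H-chromen-6-yl (coumarin A as its 7-O-methyl ether); ring B carbons carry the coumarin numbering of unit B throughout; 1, 2, 10 and 11 are assumed to be purchased; the geometry of the exocyclic C=C bond of transient 13 is left open because it is lost in the next event.

**Route**

Step 1
Reactants: 1 isoscopoletin (6-hydroxy-7-methoxy-2H-chromen-2-one); 2 2-bromo-3,4-dimethoxybenzaldehyde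
Product: 3 2-(ArA-oxy)-3,4-dimethoxybenzaldehyde
Conditions: CuI (10 mol%), picolinic acid (20 mol%), K3PO4 (2 equiv), DMSO, 90 °C, Ar
Reagents that add atoms: none
Why: Ullmann-type diaryl ether coupling, in which the ortho formyl group activates the C–Br bond of 2 towards copper, the picolinate ligand is suited to ortho-substituted partners, and the anhydrous phosphate base should leave lactone A and the aldehyde intact.

Step 2
Reactants: 3 2-(ArA-oxy)-3,4-dimethoxybenzaldehyde
Product: 5 2-(ArA-oxy)-3,4-dimethoxyphenol, via aryl formate 4 (not isolated)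
Conditions: mCPBA, CH2Cl2, 0 °C to rt; then Et3N (cat.), MeOH, rt
Reagents that add atoms: mCPBA (3-chloroperoxybenzoic acid), OOC(=O)c1cccc(Cl)c1
Why: Baeyer–Villiger (Dakin-type) oxidation, in which the aryl group, made electron-rich by the ortho aryloxy and para methoxy groups, should migrate in preference to hydrogen; the labile formate 4 is cleaved by mild methanolysis that spares lactone A, and the electron-poor C3=C4 bond of coumarin A is not epoxidised.

Step 3
Reactants: 5 2-(ArA-oxy)-3,4-dimethoxyphenol
Product: 6 2-(ArA-oxy)-6-iodo-3,4-dimethoxyphenol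
Conditions: NIS (1.05 equiv), TsOH·H2O (10 mol%), MeCN, 0 °C
Reagents that add atoms: N-iodosuccinimide, O=C1CCC(=O)N1I
Why: Electrophilic aromatic iodination, in which the free phenol ring is by far the most activated arene; its para carbon and one ortho carbon are blocked by OMe and OArA, so iodine should enter the single free ortho carbon (the future C8a), which is also para to a methoxy group.

Step 4
Reactants: 6 2-(ArA-oxy)-6-iodo-3,4-dimethoxyphenol
Product: 9 2-(ArA-oxy)-3,4-dimethoxy-6-(trimethylsilyl)phenyl trifluoromethanesulfonate, via silyl ether 7 (not isolated), via lithium phenoxide 8 (not isolated)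
Conditions: HMDS, THF, 70 °C, then evaporation; n-BuLi (1.05 equiv), THF, –100 °C; Tf2O, –100 to –78 °C
Reagents that add atoms: hexamethyldisilazane, C[Si](C)(C)N[Si](C)(C)C; trifluoromethanesulfonic anhydride, O=S(=O)(OS(=O)(=O)C(F)(F)F)C(F)(F)F
Why: One-pot O-silylation, iodine–lithium exchange, anionic 1,3 O-to-C silyl shift (retro-Brook rearrangement) and O-triflation; exchange of an aryl iodide at –100 °C is expected to outpace addition of n-BuLi to lactone A, the aryllithium is consumed at once by the intramolecular silyl shift, and phenoxide 8 is trapped by Tf2O.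

Step 5
Reactants: 9 2-(ArA-oxy)-3,4-dimethoxy-6-(trimethylsilyl)phenyl trifluoromethanesulfonate; 10 N,N-dimethylformamide; 11 dimethyl malonate
Product: 15 methyl 5-(ArA-oxy)-6,7-dimethoxy-2-oxo-2H-chromene-3-carboxylate, via aryne 12 (not isolated), via amino ortho-quinone methide 13 (not isolated), via arylidene malonate 14 (not isolated)
Conditions: CsF (4 equiv), 11 (3 equiv), DMF (10, solvent), rt, Ar
Reagents that add atoms: none
Why: Fluoride removes the silyl group from C8a and triflate leaves from C4a to give aryne 12; the DMF oxygen adds to C8a, the aryl anion at C4a closes on the iminium carbon (formal [2+2]), and the benzoxetene opens to amino ortho-quinone methide 13. The malonate anion adds to the exocyclic carbon of 13, dimethylamine is expelled to give arylidene malonate 14, and the C8a phenoxide attacks one ester group. The closest known reaction type is the three-component coupling of arynes, DMF and active methylene compounds to coumarins. The one ring formed, the pyranone of unit B, closes last at O1–C2 by 6-exo-trig acyl substitution, and no stereocentre arises. The step needs DMF to add with O at C8a and C at C4a: the inductively withdrawing C5 aryloxy group beside C4a distorts the aryne so that the nucleophile attacks the remote carbon C8a while negative charge builds at C4a. Coumarin A, the methyl ethers and the diaryl ether should be inert to CsF and malonate at room temperature.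

Step 6
Reactants: 15 methyl 5-(ArA-oxy)-6,7-dimethoxy-2-oxo-2H-chromene-3-carboxylate
Product: 16 5-(ArA-oxy)-6,7-dimethoxy-2-oxo-2H-chromene-3-carboxylic acid
Conditions: LiOH, THF/H2O, rt; then 1 M HCl
Reagents that add atoms: lithium hydroxide LiOH, [Li+].[OH-]
Why: Saponification of the methyl ester, where any lactone opened by hydroxide is a cis-2-hydroxycinnamate that should reclose on acidification.

Step 7
Reactants: 16 5-(ArA-oxy)-6,7-dimethoxy-2-oxo-2H-chromene-3-carboxylic acid
Product: 17 5-(ArA-oxy)-6,7-dimethoxy-2H-chromen-2-one (tri-O-methyl ether of the target)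
Conditions: Cu powder, quinoline, 200 °C
Reagents that add atoms: none
Why: Copper-mediated protodecarboxylation of a coumarin-3-carboxylic acid, the classical way to a 3-unsubstituted coumarin after a malonate condensation; ethers and lactones are stable under these non-nucleophilic conditions.

Step 8
Reactants: 17 5-(ArA-oxy)-6,7-dimethoxy-2H-chromen-2-one
Product: 18 6,7-dihydroxy-5-[(7-hydroxy-2-oxo-2H-chromen-6-yl)oxy]-2H-chromen-2-one (target)
Conditions: BBr3 (excess), CH2Cl2, –78 °C to rt; then MeOH, H2O
Reagents that add atoms: none
Why: Lewis acid cleavage of the three aryl methyl ethers (bromide attacks the O-methyl carbon of each borane-complexed ether), which should leave the diaryl ether and both lactones untouched.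

**Compound list**

1 | isoscopoletin (6-hydroxy-7-methoxy-2H-chromen-2-one) | COc1cc2oc(=O)ccc2cc1O | starting material
2 | 2-bromo-3,4-dimethoxybenzaldehyde | COc1ccc(C=O)c(Br)c1OC | starting material
3 | 2-[(7-methoxy-2-oxo-2H-chromen-6-yl)oxy]-3,4-dimethoxybenzaldehyde | COc1ccc(C=O)c(Oc2cc3ccc(=O)oc3cc2OC)c1OC | intermediate
4 | 2-(ArA-oxy)-3,4-dimethoxyphenyl formate (formed in the flask) | COc1ccc(OC=O)c(Oc2cc3ccc(=O)oc3cc2OC)c1OC | intermediate
5 | 2-(ArA-oxy)-3,4-dimethoxyphenol | COc1ccc(O)c(Oc2cc3ccc(=O)oc3cc2OC)c1OC | intermediate
6 | 2-(ArA-oxy)-6-iodo-3,4-dimethoxyphenol | COc1cc(I)c(O)c(Oc2cc3ccc(=O)oc3cc2OC)c1OC | intermediate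
7 | [2-(ArA-oxy)-6-iodo-3,4-dimethoxyphenoxy]trimethylsilane (formed in the flask) | COc1cc(I)c(O[Si](C)(C)C)c(Oc2cc3ccc(=O)oc3cc2OC)c1OC | intermediate
8 | lithium 2-(ArA-oxy)-3,4-dimethoxy-6-(trimethylsilyl)phenoxide (formed in the flask) | [Li+].[O-]c1c([Si](C)(C)C)cc(OC)c(OC)c1Oc1cc2ccc(=O)oc2cc1OC | intermediate
9 | 2-(ArA-oxy)-3,4-dimethoxy-6-(trimethylsilyl)phenyl trifluoromethanesulfonate (Si on C8a, OTf on C4a) | COc1cc([Si](C)(C)C)c(OS(=O)(=O)C(F)(F)F)c(Oc2cc3ccc(=O)oc3cc2OC)c1OC | intermediate
10 | N,N-dimethylformamide | CN(C)C=O | starting material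
11 | dimethyl malonate | COC(=O)CC(=O)OC | starting material
12 | 3-(ArA-oxy)-4,5-dimethoxybenzyne (triple bond between C8a and C4a; formed in the flask) | COC1=CC#CC(Oc2cc3ccc(=O)oc3cc2OC)=C1OC | intermediate
13 | 6-[(dimethylamino)methylidene]-5-(ArA-oxy)-3,4-dimethoxycyclohexa-2,4-dien-1-one (exocyclic C=C geometry undefined; formed in the flask) | CN(C)C=C1C(=O)C=C(OC)C(OC)=C1Oc1cc2ccc(=O)oc2cc1OC | intermediate
14 | dimethyl 2-{[2-hydroxy-6-(ArA-oxy)-4,5-dimethoxyphenyl]methylidene}propanedioate (present as its phenoxide; formed in the flask) | COC(=O)C(=Cc1c(O)cc(OC)c(OC)c1Oc1cc2ccc(=O)oc2cc1OC)C(=O)OC | intermediate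
15 | methyl 5-(ArA-oxy)-6,7-dimethoxy-2-oxo-2H-chromene-3-carboxylate | COC(=O)c1cc2c(Oc3cc4ccc(=O)oc4cc3OC)c(OC)c(OC)cc2oc1=O | intermediate
16 | 5-(ArA-oxy)-6,7-dimethoxy-2-oxo-2H-chromene-3-carboxylic acid | OC(=O)c1cc2c(Oc3cc4ccc(=O)oc4cc3OC)c(OC)c(OC)cc2oc1=O | intermediate
17 | 5-(ArA-oxy)-6,7-dimethoxy-2H-chromen-2-one | COc1cc2oc(=O)ccc2c(Oc2cc3ccc(=O)oc3cc2OC)c1OC | intermediate
18 | 6,7-dihydroxy-5-[(7-hydroxy-2-oxo-2H-chromen-6-yl)oxy]-2H-chromen-2-one | O=c1ccc2cc(Oc3c(O)c(O)cc4oc(=O)ccc34)c(O)cc2o1 | target

**Count and risks**

Total step count: 8. Longest linear sequence: 8 steps (1 or 2 to 18; 10 and 11 enter at step 5).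

Steps most likely to fail:

1. Step 5. Trapping of the amino ortho-quinone methide by the malonate anion may lose out to its protonation, hydrolysis or oligomerisation. Excess malonate may also add in conjugate fashion to the 3-carboxycoumarin once it has formed. Fallback: set out from 9 and separate the two events. The aryne is released with CsF in DMF without malonate and the insertion product is hydrolysed with water, the known aryne–DMF route to salicylaldehydes. This should give 2-hydroxy-6-(ArA-oxy)-4,5-dimethoxybenzaldehyde F1 with the same regiochemistry. A conventional Knoevenagel condensation of F1 with dimethyl malonate (piperidine, AcOH, MeOH, reflux), with spontaneous lactonisation, comes back to the route at 15.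

2. Step 4. n-BuLi may add to lactone A in competition with iodine–lithium exchange, or the aryllithium may be protonated before the silyl group migrates. Fallback: set out from 6 and form the C8a–Si bond without an organolithium. Acetylation (Ac2O, pyridine) gives 2-(ArA-oxy)-6-iodo-3,4-dimethoxyphenyl acetate F2. Palladium-catalysed silylation of the aryl iodide with hexamethyldisilane (Pd2(dba)3, 2-(di-tert-butylphosphino)biphenyl, LiOAc, DMF, 100 °C) should give 2-(ArA-oxy)-3,4-dimethoxy-6-(trimethylsilyl)phenyl acetate F3. Methanolysis (K2CO3, MeOH, 0 °C, acidic work-up) frees 2-(ArA-oxy)-3,4-dimethoxy-6-(trimethylsilyl)phenol F4, and triflation (Tf2O, pyridine, CH2Cl2, 0 °C) comes back to the route at 9.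

3. Step 1. Coupling at copper between two ortho-substituted partners may be slow, so that reduction of the C–Br bond or degradation of the aldehyde competes. Fallback: set out from 1 and make the same C5–O bond by uncatalysed nucleophilic aromatic substitution. The potassium phenoxide of 1 displaces fluoride from purchased 2-fluoro-3,4-dimethoxybenzaldehyde (SMILES COc1ccc(C=O)c(F)c1OC), which is activated by its ortho formyl group (K2CO3, DMF, 120 °C). This comes back to the route at 3 and makes no new intermediate.

Further compounds
F1 | step 5 | 2-hydroxy-6-[(7-methoxy-2-oxo-2H-chromen-6-yl)oxy]-4,5-dimethoxybenzaldehyde | O=Cc1c(O)cc(OC)c(OC)c1Oc1cc2ccc(=O)oc2cc1OC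
F2 | step 4 | 2-(ArA-oxy)-6-iodo-3,4-dimethoxyphenyl acetate | CC(=O)Oc1c(I)cc(OC)c(OC)c1Oc1cc2ccc(=O)oc2cc1OC
F3 | step 4 | 2-(ArA-oxy)-3,4-dimethoxy-6-(trimethylsilyl)phenyl acetate | CC(=O)Oc1c([Si](C)(C)C)cc(OC)c(OC)c1Oc1cc2ccc(=O)oc2cc1OC
F4 | step 4 | 2-(ArA-oxy)-3,4-dimethoxy-6-(trimethylsilyl)phenol | Oc1c([Si](C)(C)C)cc(OC)c(OC)c1Oc1cc2ccc(=O)oc2cc1OC
F0 | step 1 | none | none
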